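Everything rests on cutting the C26 acyl chain at C10–C11, a bond inside an unbranched, stereocentre-free polymethylene run that lies eight CH2 groups from the C1 ester and far from the phenyl ring; this featureless site is what the key step exploits. Undec-10-enoic acid 1 and benzyl alcohol 2 give the precursor, benzyl undec-10-enoate 3: finished ester, C1–C10 and a sacrificial terminal =CH2. Ruthenium-catalysed cross-metathesis of 3 with 1-heptadecene 4 (C11–C26) forges C10=C11 of enoate 5 in one operation while ethylene escapes. Because the benzylic O–CH2 bond is hydrogenolysis-labile, 5 is saturated with diimide, not over a metal, giving target 6.

Key step: step 2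

Assumption: compound 6 has no stereocentre and no stereogenic double bond, so it is achiral and no enantioselective step is needed. The carbon count closes as 10 chain carbons from 3 plus 16 from 4, giving 26.

Step 1
Reactants: 1 undec-10-enoic acid; 2 benzyl alcohol
Product: 3 benzyl undec-10-enoate
Conditions: cat. p-TsOH·H2O, toluene, Dean–Stark, reflux
Reagents that add atoms: none
Why: Fischer esterification, an acid-catalysed acyl substitution driven to completion by azeotropic removal of water; the isolated terminal alkene is not protonated by catalytic sulfonic acid in toluene, and no stereocentre is involved.

Step 2
Reactants: 3 benzyl undec-10-enoate; 4 1-heptadecene (4 equiv, filtered through basic alumina and degassed)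
Product: 5 benzyl (E)-hexacos-10-enoate
Conditions: Grubbs second-generation catalyst (2 mol %), 1,4-benzoquinone (10 mol %), CH2Cl2, 40 °C, Ar sparge; then ethyl vinyl ether, SiO2
Reagents that add atoms: none
Why: Olefin cross-metathesis through the metal-alkylidene cycle: the ruthenium carbene adds to each terminal alkene in a [2+2] cycloaddition, the ruthenacyclobutane cycloreverts, and the escape of ethylene into the argon stream pulls the exchange towards the internal C10=C11 alkene. The closest known reaction type is the cross-metathesis of two unhindered aliphatic 1-alkenes of equal reactivity, which is routine for ω-unsaturated fatty esters. No ring is closed and no stereocentre is formed, and the geometry of the new alkene (E expected to dominate) is irrelevant because step 3 deletes it. Cross-selectivity cannot come from the substrates themselves, so it is secured by a fourfold excess of the recoverable hydrocarbon 4 and by chromatography, in which ester-free, monoester and diester fractions differ clearly in polarity, while the self-metathesis products remain metathesis-active and can be resubmitted. Positional fidelity is secured by 1,4-benzoquinone, which intercepts ruthenium hydrides, together with peroxide-free 4, a mild temperature and a prompt vinyl ether quench, so that chain-walked homologues should not arise. The ester carbonyl sits eight methylene groups from the reacting alkene and is too remote to chelate or deactivate the metal.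

Step 3
Reactants: 5 benzyl (E)-hexacos-10-enoate
Product: 6 benzyl hexacosanoate
Conditions: TsNHNH2 (excess, in portions), NaOAc, DME/H2O, reflux
Reagents that add atoms: none
Why: Diimide reduction: cis-HN=NH, released by base-assisted loss of sulfinate from the sulfonyl hydrazide, delivers two hydrogen atoms to the unpolarised C10=C11 bond through a concerted six-membered transition state driven by loss of N2, a pathway that cannot cleave the benzylic C–O bond or reduce the ester carbonyl and the arene, and that creates no stereocentre.

Compound list
1 | undec-10-enoic acid | C=CCCCCCCCCC(=O)O | starting material
2 | benzyl alcohol | OCc1ccccc1 | starting material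
3 | benzyl undec-10-enoate | C=CCCCCCCCCC(=O)OCc1ccccc1 | intermediate
4 | 1-heptadecene | C=CCCCCCCCCCCCCCCC | starting material
5 | benzyl (E)-hexacos-10-enoate (drawn as the expected major isomer; any Z isomer formed with it is reduced alike) | CCCCCCCCCCCCCCC/C=C/CCCCCCCCC(=O)OCc1ccccc1 | intermediate
6 | benzyl hexacosanoate | CCCCCCCCCCCCCCCCCCCCCCCCCC(=O)OCc1ccccc1 | target

Total step count: 3
Longest linear sequence: 3 steps (1 → 3 → 5 → 6)

Steps most likely to fail

1. Step 2 (key step).
- **Risk:** Unselective self-metathesis of each partner may erode the throughput of cross product. Ruthenium hydride species may also move the double bond before or after the exchange, which would scramble the chain length by single carbons in a way no later purification can repair.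
- **Fallback (carbonyl olefination instead of alkylidene exchange):** It sets out from 3, whose terminal alkene is cleaved by ozonolysis (O3, CH2Cl2, −78 °C; then Me2S) to benzyl 10-oxodecanoate F1. Commercial hexadecyltriphenylphosphonium bromide is deprotonated with NaHMDS in THF to hexadecylidene(triphenyl)phosphorane F2. A Wittig reaction of F2 with F1 from −78 °C to room temperature should give benzyl (Z)-hexacos-10-enoate F3, the geometric isomer of 5 with the same C10=C11 bond. F3 takes the place of 5 under the diimide conditions of step 3, so the fallback comes back to the route at 6. Both chain lengths are fixed by the reagents and nothing equilibrates, so chain-length scrambling is excluded.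

2. Step 3.
- **Risk:** The reduction may stall short of full conversion, because diimide disproportionates faster than a 1,2-dialkyl alkene captures it and because the waxy substrate dissolves poorly in the aqueous medium. Unreduced material would then co-elute and co-crystallise with the product.
- **Fallback (give up chemoselectivity and rebuild the ester):** It sets out from 5, which is hydrogenated exhaustively (H2, Pd/C, THF/EtOAc, 40 °C). This deliberately saturates the alkene and hydrogenolyses the benzyl group to give hexacosanoic acid F4, which is purified by recrystallisation. F4 is then esterified with 2 under the conditions of step 1 (cat. p-TsOH, toluene, Dean–Stark), hot toluene being a good solvent for the long-chain acid. The route is rejoined at 6.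

3. Step 1.
- **Risk:** The esterification may stall at equilibrium if water removal is inefficient, and the benzylic alcohol may self-etherify under acid. At worst, trace acid-induced migration of the terminal alkene would resurface later as a chain-length error.
- **Fallback (form the O–CH2 bond instead of the acyl–O bond):** It sets out from 1, which is deprotonated with K2CO3 in DMF to potassium undec-10-enoate F5. SN2 alkylation of F5 with benzyl bromide at room temperature is irreversible and acid-free, and it comes back to the route at 3.

Further compounds
F1 | step 2 | benzyl 10-oxodecanoate | O=CCCCCCCCCC(=O)OCc1ccccc1
F2 | step 2 | hexadecylidene(triphenyl)phosphorane | CCCCCCCCCCCCCCCC=P(c1ccccc1)(c1ccccc1)c1ccccc1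
F3 | step 2 | benzyl (Z)-hexacos-10-enoate | CCCCCCCCCCCCCCC/C=C\CCCCCCCCC(=O)OCc1ccccc1
F4 | step 3 | hexacosanoic acid | CCCCCCCCCCCCCCCCCCCCCCCCCC(=O)O
F5 | step 1 | potassium undec-10-enoate | C=CCCCCCCCCC(=O)[O-].[K+]
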